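**Plan**
The retrosynthesis cuts ring A (the quinone ring) at C1–C8a and C2–C3, which removes C1–C2 as dimethyl oxalate and leaves an o-iodoaryl methyl ketone. It then cuts the C8–aryl and C6–CH2 bonds back to a dihalogenated 2-aminoacetophenone.
Forward: the NH2 group of 1 places iodine para and bromine ortho; the two halogens are exchanged for the benzyl group (Negishi) and the aryl group (Suzuki–Miyaura); NH2 then becomes iodide; ring A is closed last on the finished ring B.
Enabling feature: C1–C2 is a vicinal dioxygenated pair at the oxalic acid level, flanked by C3 (alpha to the C4 carbonyl, a donor as its enolate) and by C8a (ortho to the C4 acyl group, a donor only after iodine–lithium exchange, a polarity reversal).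
The 1,4-C,C-dianion therefore closes ring A on oxalate in one operation, and the hydroxyquinone obtained is methylated and debenzylated.
The target has no stereocentre, so no stereocontrol is required.

Key step: step 6

Assumption: compounds 1, 4, 7 and 11 are taken as purchasable, and both phenols are carried as benzyl ethers until the last step.

Step 1
Reactants: 1 1-(2-amino-4-methylphenyl)ethan-1-one
Product: 2 1-(2-amino-5-iodo-4-methylphenyl)ethan-1-one
Conditions: NIS (1.05 equiv), AcOH (cat.), MeCN, 0 °C to rt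
Reagents that add atoms: N-iodosuccinimide, O=C1CCC(=O)N1I
Why: Electrophilic aromatic iodination should go para to NH2 (C5), because the other activated position (C3) is flanked by NH2 and CH3.

Step 2
Reactants: 2 1-(2-amino-5-iodo-4-methylphenyl)ethan-1-one
Product: 3 1-(2-amino-3-bromo-5-iodo-4-methylphenyl)ethan-1-one
Conditions: NBS (1.05 equiv), MeCN, 0 °C to rt, dark
Reagents that add atoms: N-bromosuccinimide, O=C1CCC(=O)N1Br
Why: Electrophilic aromatic bromination should take the one remaining position ortho to NH2, which puts the less reactive halogen on the more hindered carbon.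

Step 3
Reactants: 3 1-(2-amino-3-bromo-5-iodo-4-methylphenyl)ethan-1-one; 4 4-(benzyloxy)-3-methoxybenzyl chloride
Product: 6 1-{2-amino-5-[4-(benzyloxy)-3-methoxybenzyl]-3-bromo-4-methylphenyl}ethan-1-one, via benzylzinc chloride 5 (not isolated)
Conditions: 4, Zn dust, LiCl, THF, rt; then 3, Pd(OAc)2 (2 mol %), SPhos (4 mol %), THF, rt, slow addition of 5 (1.2 equiv)
Reagents that add atoms: none
Why: Negishi coupling of a benzylic zinc reagent should occur at the unhindered C–I bond well before the di-ortho-substituted C–Br bond, and benzylic zinc reagents tolerate a free aniline N–H and a ketone.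

Step 4
Reactants: 6 1-{2-amino-5-[4-(benzyloxy)-3-methoxybenzyl]-3-bromo-4-methylphenyl}ethan-1-one; 7 [4-(benzyloxy)-3-methoxyphenyl]boronic acid
Product: 8 1-{2-amino-3-[4-(benzyloxy)-3-methoxyphenyl]-5-[4-(benzyloxy)-3-methoxybenzyl]-4-methylphenyl}ethan-1-one
Conditions: Pd(OAc)2 (3 mol %), SPhos (6 mol %), K3PO4, toluene/H2O, 100 °C
Reagents that add atoms: none
Why: Suzuki–Miyaura coupling with a bulky biarylphosphine should join the hindered bromide to an unhindered boronic acid without affecting the free NH2 or the ketone.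

Step 5
Reactants: 8 1-{2-amino-3-[4-(benzyloxy)-3-methoxyphenyl]-5-[4-(benzyloxy)-3-methoxybenzyl]-4-methylphenyl}ethan-1-one
Product: 10 1-{3-[4-(benzyloxy)-3-methoxyphenyl]-5-[4-(benzyloxy)-3-methoxybenzyl]-2-iodo-4-methylphenyl}ethan-1-one, via diazonium tosylate 9 (not isolated)
Conditions: t-BuONO (1.2 equiv), p-TsOH·H2O (3 equiv), MeCN, 0 °C; then KI (2.5 equiv), H2O, 0 °C to rt
Reagents that add atoms: potassium iodide, [K+].[I-]
Why: Sandmeyer-type iododediazoniation should replace the amino group by iodine exactly at the carbon between the acetyl-bearing and aryl-bearing carbons, as 2-aminoacetophenones are routinely converted into 2-iodoacetophenones in this way.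

Step 6
Reactants: 10 1-{3-[4-(benzyloxy)-3-methoxyphenyl]-5-[4-(benzyloxy)-3-methoxybenzyl]-2-iodo-4-methylphenyl}ethan-1-one; 11 dimethyl oxalate
Product: 14 8-[4-(benzyloxy)-3-methoxyphenyl]-6-[4-(benzyloxy)-3-methoxybenzyl]-2-hydroxy-7-methylnaphthalene-1,4-dione, via aryllithium enolate 12 (not isolated), via glyoxylate enolate 13 (not isolated)
Conditions: LiN(SiMe3)2 (1.1 equiv), THF, −78 °C; t-BuLi (2.1 equiv), −78 °C; 11 (1.05 equiv), −78 °C to rt; aq. HCl
Reagents that add atoms: none
Why: Proposed new method: LiN(SiMe3)2 should turn the only enolisable site, the acetyl CH3, into the lithium enolate, which masks the ketone while t-BuLi exchanges iodine for lithium at C8a to give the 1,4-C,C-dianion 12; the aryllithium should add first to one ester carbon of 11 (C1–C8a, glyoxylate 13), and on warming the enolate carbon C3 should attack the second ester carbon (C2–C3) with loss of methoxide, the triketone being drained irreversibly as the lithium salt of the 2-hydroxy-1,4-quinone. The closest known reaction types are the acylation of aryllithiums by dialkyl oxalates to aryl glyoxylates, the Parham-type cyclization of aryllithiums made by halogen–metal exchange, and the Claisen condensation of aryl methyl ketones with oxalates; joining them on one o-lithioaryl ketone enolate is the new element. Ring A closes in a 6-(enolendo)-exo-trig Claisen mode, whereas aldol attack of C3 on the C1 ketone would be a disfavoured and reversible 5-(enolendo)-exo-trig closure. No stereocentre is formed. The step needs regiocontrol between the two carbons ortho to the acyl group (C8a against C5), which the iodine secures because it stands only where the directing amino group stood; it also needs t-BuLi to choose C–I over C=O and over the diarylmethane CH2, which the enolate and the rate of exchange at −78 °C secure. Using about one equivalent of 11 should keep the enolate from capturing a second oxalate before ring closure.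

Step 7
Reactants: 14 8-[4-(benzyloxy)-3-methoxyphenyl]-6-[4-(benzyloxy)-3-methoxybenzyl]-2-hydroxy-7-methylnaphthalene-1,4-dione
Product: 15 8-[4-(benzyloxy)-3-methoxyphenyl]-6-[4-(benzyloxy)-3-methoxybenzyl]-2-methoxy-7-methylnaphthalene-1,4-dione
Conditions: MeOH/THF, conc. H2SO4 (cat.), 65 °C
Reagents that add atoms: methanol, CO
Why: Acid-catalysed etherification of the vinylogous carboxylic acid (Fischer-type) should give the thermodynamically preferred 2-methoxy-1,4-quinone, while the aryl benzyl ethers are inert to methanolic acid.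

Step 8
Reactants: 15 8-[4-(benzyloxy)-3-methoxyphenyl]-6-[4-(benzyloxy)-3-methoxybenzyl]-2-methoxy-7-methylnaphthalene-1,4-dione
Product: 17 larreantin, 8-(4-hydroxy-3-methoxyphenyl)-6-(4-hydroxy-3-methoxybenzyl)-2-methoxy-7-methylnaphthalene-1,4-dione, via hydroquinone 16 (not isolated)
Conditions: H2 (1 atm), 10% Pd/C, EtOAc/MeOH, rt; filter; then air, rt
Reagents that add atoms: none
Why: Hydrogenolysis should cleave both benzyl ethers while the quinone is reduced only reversibly to its hydroquinone, which air should reoxidise to the quinone.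

**Compound list**
1 | 1-(2-amino-4-methylphenyl)ethan-1-one | CC(=O)c1ccc(C)cc1N | starting material
2 | 1-(2-amino-5-iodo-4-methylphenyl)ethan-1-one | CC(=O)c1cc(I)c(C)cc1N | intermediate
3 | 1-(2-amino-3-bromo-5-iodo-4-methylphenyl)ethan-1-one | CC(=O)c1cc(I)c(C)c(Br)c1N | intermediate
4 | 4-(benzyloxy)-3-methoxybenzyl chloride | COc1cc(CCl)ccc1OCc1ccccc1 | starting material
5 | [4-(benzyloxy)-3-methoxybenzyl]zinc chloride | COc1cc(C[Zn]Cl)ccc1OCc1ccccc1 | intermediate
6 | 1-{2-amino-5-[4-(benzyloxy)-3-methoxybenzyl]-3-bromo-4-methylphenyl}ethan-1-one | CC(=O)c1cc(Cc2ccc(OCc3ccccc3)c(OC)c2)c(C)c(Br)c1N | intermediate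
7 | [4-(benzyloxy)-3-methoxyphenyl]boronic acid | COc1cc(B(O)O)ccc1OCc1ccccc1 | starting material
8 | 1-{2-amino-3-[4-(benzyloxy)-3-methoxyphenyl]-5-[4-(benzyloxy)-3-methoxybenzyl]-4-methylphenyl}ethan-1-one | CC(=O)c1cc(Cc2ccc(OCc3ccccc3)c(OC)c2)c(C)c(-c2ccc(OCc3ccccc3)c(OC)c2)c1N | intermediate
9 | 2-acetyl-6-[4-(benzyloxy)-3-methoxyphenyl]-4-[4-(benzyloxy)-3-methoxybenzyl]-5-methylbenzenediazonium 4-methylbenzenesulfonate | CC(=O)c1cc(Cc2ccc(OCc3ccccc3)c(OC)c2)c(C)c(-c2ccc(OCc3ccccc3)c(OC)c2)c1[N+]#N.Cc1ccc(cc1)S(=O)(=O)[O-] | intermediate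
10 | 1-{3-[4-(benzyloxy)-3-methoxyphenyl]-5-[4-(benzyloxy)-3-methoxybenzyl]-2-iodo-4-methylphenyl}ethan-1-one | CC(=O)c1cc(Cc2ccc(OCc3ccccc3)c(OC)c2)c(C)c(-c2ccc(OCc3ccccc3)c(OC)c2)c1I | intermediate
11 | dimethyl oxalate | COC(=O)C(=O)OC | starting material
12 | lithium 1-{3-[4-(benzyloxy)-3-methoxyphenyl]-5-[4-(benzyloxy)-3-methoxybenzyl]-2-lithio-4-methylphenyl}ethen-1-olate | [Li]OC(=C)c1cc(Cc2ccc(OCc3ccccc3)c(OC)c2)c(C)c(-c2ccc(OCc3ccccc3)c(OC)c2)c1[Li] | intermediate
13 | lithium enolate of methyl 2-{2-acetyl-6-[4-(benzyloxy)-3-methoxyphenyl]-4-[4-(benzyloxy)-3-methoxybenzyl]-5-methylphenyl}-2-oxoacetate | [Li]OC(=C)c1cc(Cc2ccc(OCc3ccccc3)c(OC)c2)c(C)c(-c2ccc(OCc3ccccc3)c(OC)c2)c1C(=O)C(=O)OC | intermediate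
14 | 8-[4-(benzyloxy)-3-methoxyphenyl]-6-[4-(benzyloxy)-3-methoxybenzyl]-2-hydroxy-7-methylnaphthalene-1,4-dione | OC1=CC(=O)c2cc(Cc3ccc(OCc4ccccc4)c(OC)c3)c(C)c(-c3ccc(OCc4ccccc4)c(OC)c3)c2C1=O | intermediate
15 | 8-[4-(benzyloxy)-3-methoxyphenyl]-6-[4-(benzyloxy)-3-methoxybenzyl]-2-methoxy-7-methylnaphthalene-1,4-dione | COC1=CC(=O)c2cc(Cc3ccc(OCc4ccccc4)c(OC)c3)c(C)c(-c3ccc(OCc4ccccc4)c(OC)c3)c2C1=O | intermediate
16 | 8-(4-hydroxy-3-methoxyphenyl)-6-(4-hydroxy-3-methoxybenzyl)-2-methoxy-7-methylnaphthalene-1,4-diol | COc1cc(O)c2cc(Cc3ccc(O)c(OC)c3)c(C)c(-c3ccc(O)c(OC)c3)c2c1O | intermediate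
17 | larreantin, 8-(4-hydroxy-3-methoxyphenyl)-6-(4-hydroxy-3-methoxybenzyl)-2-methoxy-7-methylnaphthalene-1,4-dione | COC1=CC(=O)c2cc(Cc3ccc(O)c(OC)c3)c(C)c(-c3ccc(O)c(OC)c3)c2C1=O | target

**Step count and risks**
Total steps: 8. Longest linear sequence: 8 steps (1 to 17); compounds 4, 7 and 11 enter directly.

Step 6 (bears the label). What may go wrong: proton transfer to the hindered aryllithium before it is acylated, capture of a second oxalate by the enolate, or closure stopping at the open glyoxylate. The fallback uses known chemistry and sets out from 10. Palladium-catalysed α-arylation with the Reformatsky reagent of tert-butyl bromoacetate (BrZnCH2CO2t-Bu, Pd(dba)2, P(t-Bu)3, THF, rt) should give tert-butyl 2-{2-acetyl-6-[4-(benzyloxy)-3-methoxyphenyl]-4-[4-(benzyloxy)-3-methoxybenzyl]-5-methylphenyl}acetate F1. KOt-Bu in THF should then close ring A by Claisen condensation of the acetyl enolate on the ester to give 5-[4-(benzyloxy)-3-methoxyphenyl]-7-[4-(benzyloxy)-3-methoxybenzyl]-6-methylnaphthalene-1,3-diol F2. Autoxidation of F2 (O2, KOt-Bu, t-BuOH, rt) at its free C4 position, the carbon that becomes C1 of the quinone, should give hydroxyquinone 14, where the route is rejoined.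

Step 5. What may go wrong: cyclisation of the diazonium ion onto the enol of the ortho acetyl group (Borsche-type cinnoline formation), or attack of the nitrosating agent on the two dialkoxybenzene rings before iodide traps the diazonium ion. The fallback moves the diazotisation to 3, where no electron-rich ring is present, and stores the nitrogen as a triazene. From 3, NaNO2/HCl at 0 °C followed by pyrrolidine/K2CO3 should give 1-[3-bromo-5-iodo-4-methyl-2-(pyrrolidin-1-yldiazenyl)phenyl]ethan-1-one F3. Negishi coupling with 5 as in step 3 should give the benzylated triazene F4, and Suzuki–Miyaura coupling with 7 as in step 4 should give the biaryl triazene F5; the triazene also removes the acidic N–H from both couplings. Heating F5 with MeI (sealed tube, 100 °C) should release the diazonium iodide in the absence of any nitrosating agent and give iodide 10, where the route is rejoined.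

Step 3. What may go wrong: protonation of the benzylzinc reagent by the N–H bonds, homocoupling during zinc insertion into the electron-rich benzyl chloride, or competing oxidative addition at the C–Br bond. The fallback changes the coupling manifold from zinc to boron and sets out from 4 and 3. Palladium-catalysed borylation of 4 (B2pin2, Pd2(dba)3, tris(4-methoxyphenyl)phosphine, KOAc, toluene, 50 °C) should give 2-[4-(benzyloxy)-3-methoxybenzyl]-4,4,5,5-tetramethyl-1,3,2-dioxaborolane F6. Suzuki–Miyaura coupling of F6 with 3 (Pd(dppf)Cl2, Cs2CO3, THF/H2O, 60 °C) should then give 6, where the route is rejoined; the boron reagent is not basic, and the iodide should still react before the hindered bromide.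

**Further compounds**
F1 | step 6 | tert-butyl 2-{2-acetyl-6-[4-(benzyloxy)-3-methoxyphenyl]-4-[4-(benzyloxy)-3-methoxybenzyl]-5-methylphenyl}acetate | CC(=O)c1cc(Cc2ccc(OCc3ccccc3)c(OC)c2)c(C)c(-c2ccc(OCc3ccccc3)c(OC)c2)c1CC(=O)OC(C)(C)C
F2 | step 6 | 5-[4-(benzyloxy)-3-methoxyphenyl]-7-[4-(benzyloxy)-3-methoxybenzyl]-6-methylnaphthalene-1,3-diol | Oc1cc(O)c2cc(Cc3ccc(OCc4ccccc4)c(OC)c3)c(C)c(-c3ccc(OCc4ccccc4)c(OC)c3)c2c1
F3 | step 5 | 1-{3-bromo-5-iodo-4-methyl-2-[(E)-pyrrolidin-1-yldiazenyl]phenyl}ethan-1-one | CC(=O)c1cc(I)c(C)c(Br)c1/N=N/N1CCCC1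
F4 | step 5 | 1-{5-[4-(benzyloxy)-3-methoxybenzyl]-3-bromo-4-methyl-2-[(E)-pyrrolidin-1-yldiazenyl]phenyl}ethan-1-one | CC(=O)c1cc(Cc2ccc(OCc3ccccc3)c(OC)c2)c(C)c(Br)c1/N=N/N1CCCC1
F5 | step 5 | 1-{3-[4-(benzyloxy)-3-methoxyphenyl]-5-[4-(benzyloxy)-3-methoxybenzyl]-4-methyl-2-[(E)-pyrrolidin-1-yldiazenyl]phenyl}ethan-1-one | CC(=O)c1cc(Cc2ccc(OCc3ccccc3)c(OC)c2)c(C)c(-c2ccc(OCc3ccccc3)c(OC)c2)c1/N=N/N1CCCC1
F6 | step 3 | 2-[4-(benzyloxy)-3-methoxybenzyl]-4,4,5,5-tetramethyl-1,3,2-dioxaborolane | COc1cc(CB2OC(C)(C)C(C)(C)O2)ccc1OCc1ccccc1
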